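**Retrosynthetic overview**

1. The target (labdane numbering) is traced back to methyl 2α-hydroxy-15-(4-methoxybenzyloxy)-18-norlabda-7,13E-dien-19-oate by C15 acetylation/desilylation, C19 ester reduction and α-face methylation of C4.
2. Ring A is closed last through C2–C3 by a SmI2 ketyl–olefin coupling of a C2 aldehyde (arm on C10) with a 2-substituted acrylate (C3=C4–C19, on C5). The enabling feature is the γ-hydroxy ester pattern O–C2–C3–C4–C19 of ring A, carried on trans-diequatorial arms at C10 and C5 of ring B.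
3. The seco precursor comes from a ring-B cyclohexenol: the C9 side chain by phosphine-directed syn-SN2′ organocopper substitution (C7–O to C9–C11, alkene moves to C7=C8), the acrylate from a C5 ethynyl group, the aldehyde from a C1 enol ether.
4. Ring B is formed first by an auxiliary-controlled Diels–Alder reaction of a 1-amino-3-siloxy diene with an (E)-2-methyl enynal, which sets C5 and C10.

Key step: step 17

Convention: labdane numbering (C1–C20) is used for every intermediate; β is the face of the C20 methyl on C10, α the opposite face; TBS = tert-butyldimethylsilyl, TMS = trimethylsilyl, PMB = 4-methoxybenzyl.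

Assumption (chemistry): the (2R,5R) antipode of the diphenylpyrrolidine auxiliary is taken to expose the diene face that leads to the (1R,6R) adduct 9; should the sense be opposite, the (2S,5S) antipode is used and nothing else changes.

**Route**

Step 1
Reactants: 1 (E)-4-methoxybut-3-en-2-one; 2 (2R,5R)-2,5-diphenylpyrrolidine
Product: 3 (E)-4-[(2R,5R)-2,5-diphenylpyrrolidin-1-yl]but-3-en-2-one
Conditions: MeOH, 50 °C
Reagents that add atoms: none
Why: Conjugate addition–elimination of the secondary amine on the β-methoxy enone should give the vinylogous amide with loss of methanol.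

Step 2
Reactants: 3 (E)-4-[(2R,5R)-2,5-diphenylpyrrolidin-1-yl]but-3-en-2-one
Product: 4 (2R,5R)-1-[(1E)-3-(tert-butyldimethylsilyloxy)buta-1,3-dien-1-yl]-2,5-diphenylpyrrolidine
Conditions: KN(SiMe3)2, THF, −78 °C; then TBS chloride, −78 °C to rt
Reagents that add atoms: tert-butyldimethylsilyl chloride, CC(C)(C)[Si](C)(C)Cl
Why: Kinetic deprotonation of the acetyl methyl group and O-silylation of the cross-conjugated enolate should give the 1-amino-3-siloxy diene.

Step 3
Reactants: 5 3-(trimethylsilyl)prop-2-ynal; 6 2-(triphenylphosphoranylidene)propanal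
Product: 7 (E)-2-methyl-5-(trimethylsilyl)pent-2-en-4-ynal
Conditions: CH2Cl2, 0 °C to rt
Reagents that add atoms: none
Why: Wittig olefination with the stabilised ylide is E-selective, so the alkynyl group should end up trans to the formyl group.

Step 4
Reactants: 4 (2R,5R)-1-[(1E)-3-(tert-butyldimethylsilyloxy)buta-1,3-dien-1-yl]-2,5-diphenylpyrrolidine; 7 (E)-2-methyl-5-(trimethylsilyl)pent-2-en-4-ynal
Product: 9 (1R,6R)-1-methyl-4-oxo-6-[(trimethylsilyl)ethynyl]cyclohex-2-ene-1-carbaldehyde, via Diels–Alder adduct 8 (not isolated)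
Conditions: toluene, −20 °C to rt; then 1 M aqueous HCl, THF, 0 °C
Reagents that add atoms: none
Why: In this normal-demand Diels–Alder reaction the nucleophilic CH2 terminus (C6) bonds to the enal β-carbon (C5) and the amino-bearing carbon (C9) to C10, the E geometry of 7 is transferred suprafacially so that CHO on C10 and alkynyl on C5 are trans, the C2-symmetric pyrrolidine shields one diene face and thereby fixes the absolute configuration of C5 and C10, and acid hydrolysis of the silyl enol ether with β-elimination of the amine gives the enone and erases C9.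

Step 5
Reactants: 9 (1R,6R)-1-methyl-4-oxo-6-[(trimethylsilyl)ethynyl]cyclohex-2-ene-1-carbaldehyde
Product: 10 (1S,6R)-3-iodo-1-methyl-4-oxo-6-[(trimethylsilyl)ethynyl]cyclohex-2-ene-1-carbaldehyde
Conditions: I2, pyridine, CH2Cl2, rt
Reagents that add atoms: iodine, [I][I]
Why: Pyridine-mediated α-iodination of the enone (Baylis–Hillman-type addition at C9, iodination at C8, elimination) installs the handle for the C17 methyl group, as is known for 4,4-disubstituted cyclohexenones.

Step 6
Reactants: 10 (1S,6R)-3-iodo-1-methyl-4-oxo-6-[(trimethylsilyl)ethynyl]cyclohex-2-ene-1-carbaldehyde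
Product: 11 (1R,6R)-1,3-dimethyl-4-oxo-6-[(trimethylsilyl)ethynyl]cyclohex-2-ene-1-carbaldehyde
Conditions: Me4Sn, Pd2(dba)3 (dba = dibenzylideneacetone), AsPh3, CuI, N-methylpyrrolidone, 60 °C
Reagents that add atoms: tetramethylstannane, C[Sn](C)(C)C
Why: Stille coupling of the α-iodoenone should transfer methyl to C8 under neutral conditions that spare the aldehyde and the alkynylsilane.

Step 7
Reactants: 11 (1R,6R)-1,3-dimethyl-4-oxo-6-[(trimethylsilyl)ethynyl]cyclohex-2-ene-1-carbaldehyde; 12 (methoxymethyl)triphenylphosphonium chloride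
Product: 13 (4R,5R)-4-(2-methoxyethenyl)-2,4-dimethyl-5-[(trimethylsilyl)ethynyl]cyclohex-2-en-1-one (E/Z mixture at the enol ether)
Conditions: 12, KN(SiMe3)2, THF, 0 °C; then 11, −78 °C to 0 °C
Reagents that add atoms: none
Why: Wittig methoxymethylenation should occur at the aldehyde in preference to the conjugated α-substituted ketone and adds C2 as a masked aldehyde.

Step 8
Reactants: 13 (4R,5R)-4-(2-methoxyethenyl)-2,4-dimethyl-5-[(trimethylsilyl)ethynyl]cyclohex-2-en-1-one
Product: 14 (1S,4R,5R)-4-(2-methoxyethenyl)-2,4-dimethyl-5-[(trimethylsilyl)ethynyl]cyclohex-2-en-1-ol (7β-OH)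
Conditions: (R)-1-methyl-3,3-diphenyltetrahydro-1H,3H-pyrrolo[1,2-c][1,3,2]oxazaborole (0.2 equiv), catecholborane, toluene, −78 °C
Reagents that add atoms: none
Why: In this Corey–Bakshi–Shibata reduction the α-methyl alkenyl side acts as the large group, so the (R)-oxazaborolidine should deliver hydride under reagent control to give the 7β (1S) carbinol, cis to the C5 alkynyl group.

Step 9
Reactants: 14 (1S,4R,5R)-4-(2-methoxyethenyl)-2,4-dimethyl-5-[(trimethylsilyl)ethynyl]cyclohex-2-en-1-ol
Product: 15 (1S,4R,5R)-4-(2-methoxyethenyl)-2,4-dimethyl-5-[(trimethylsilyl)ethynyl]cyclohex-2-en-1-yl 2-(diphenylphosphino)benzoate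
Conditions: 2-(diphenylphosphino)benzoic acid, N,N'-dicyclohexylcarbodiimide, 4-(dimethylamino)pyridine, CH2Cl2, rt
Reagents that add atoms: 2-(diphenylphosphino)benzoic acid, OC(=O)c1ccccc1P(c1ccccc1)c1ccccc1
Why: Steglich esterification proceeds with retention at C7 and attaches a leaving group that carries a phosphine for copper delivery.

Step 10
Reactants: 16 4-(tert-butyldimethylsilyloxy)but-1-yne
Product: 18 (2E)-5-(tert-butyldimethylsilyloxy)-3-methylpent-2-en-1-ol, via alkenylalane 17 (not isolated)
Conditions: AlMe3, Cp2ZrCl2 (0.25 equiv), CH2Cl2, 0 °C to rt; then n-BuLi, THF, −78 °C; then (CH2O)n, rt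
Reagents that add atoms: trimethylaluminium, C[Al](C)C; formaldehyde (as paraformaldehyde), C=O
Why: Zirconocene-catalysed syn-methylalumination places methyl on the internal alkyne carbon and the derived alanate is hydroxymethylated with retention, which fixes the E trisubstituted C13=C14 alkene.

Step 11
Reactants: 18 (2E)-5-(tert-butyldimethylsilyloxy)-3-methylpent-2-en-1-ol
Product: 19 tert-butyl{[(3E)-5-(4-methoxybenzyloxy)-3-methylpent-3-en-1-yl]oxy}dimethylsilane
Conditions: NaH, 4-methoxybenzyl chloride, Bu4NI (cat.), THF/DMF, 0 °C to rt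
Reagents that add atoms: 4-methoxybenzyl chloride, COc1ccc(CCl)cc1
Why: Williamson etherification protects the allylic C15 oxygen with a group that is later removed oxidatively in the presence of silyl ethers.

Step 12
Reactants: 19 tert-butyl{[(3E)-5-(4-methoxybenzyloxy)-3-methylpent-3-en-1-yl]oxy}dimethylsilane
Product: 20 (3E)-5-(4-methoxybenzyloxy)-3-methylpent-3-en-1-ol
Conditions: Bu4NF, THF, rt
Reagents that add atoms: none
Why: Fluoride cleaves the primary silyl ether and leaves the PMB ether untouched.

Step 13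
Reactants: 20 (3E)-5-(4-methoxybenzyloxy)-3-methylpent-3-en-1-ol
Product: 21 1-{[(2E)-5-bromo-3-methylpent-2-en-1-yl]oxymethyl}-4-methoxybenzene
Conditions: CBr4, PPh3, CH2Cl2, 0 °C
Reagents that add atoms: carbon tetrabromide, BrC(Br)(Br)Br
Why: The Appel reaction converts the primary homoallylic alcohol into the bromide under neutral conditions.

Step 14
Reactants: 15 (1S,4R,5R)-4-(2-methoxyethenyl)-2,4-dimethyl-5-[(trimethylsilyl)ethynyl]cyclohex-2-en-1-yl 2-(diphenylphosphino)benzoate; 21 1-{[(2E)-5-bromo-3-methylpent-2-en-1-yl]oxymethyl}-4-methoxybenzene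
Product: 24 ring-B alkyne (cyclohex-7-ene with 9β-[(3E)-5-(4-methoxybenzyloxy)-3-methylpent-3-enyl]; 8,10β-dimethyl; 10α-(2-methoxyethenyl); 5β-ethynyl), via Grignard reagent 22 (not isolated), via silylalkyne 23 (not isolated)
Conditions: 21, Mg, THF, rt; then 15, CuBr·SMe2 (0.5 equiv), Et2O, rt, slow addition of 22; then MeOH, K2CO3, rt
Reagents that add atoms: none
Why: The organocopper formed from 22 is held by the ortho-phosphine of the benzoate and should attack C9 on the face of the departing C7–O bond (directed syn-SN2′ allylic substitution), which moves the alkene to C7=C8 and sets C9 with the side chain β and cis to the C20 methyl, after which K2CO3/MeOH removes the alkynyl silane.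

Step 15
Reactants: 24 ring-B alkyne
Product: 26 ring-B acrylate (as 24 but with 5β-[1-(methoxycarbonyl)ethenyl] in place of ethynyl), via alkenylalane 25 (not isolated)
Conditions: NiCl2(dppp) (3 mol %; dppp = 1,3-bis(diphenylphosphino)propane), i-Bu2AlH, THF, 0 °C to rt; then methyl chloroformate, 0 °C to rt
Reagents that add atoms: methyl chloroformate, COC(=O)Cl
Why: Nickel-catalysed Markovnikov hydroalumination places aluminium on the internal alkyne carbon C4 and the alkenylalane is acylated by the chloroformate with retention, which gives the 2-substituted acrylate carrying C19.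

Step 16
Reactants: 26 ring-B acrylate
Product: 27 ring-B aldehyde acrylate (as 26 but with 10α-(2-oxoethyl) in place of 2-methoxyethenyl)
Conditions: 0.5 M aqueous HCl, THF, 0 °C to rt
Reagents that add atoms: water, O
Why: Acid-catalysed hydrolysis of the methyl enol ether (protonation at C1, hydration of the oxocarbenium ion, loss of methanol) unmasks the C2 aldehyde under conditions mild enough for the acrylate and the allylic PMB ether.

Step 17
Reactants: 27 ring-B aldehyde acrylate
Product: 28 methyl 2α-hydroxy-15-(4-methoxybenzyloxy)-18-norlabda-7,13E-dien-19-oate (4β-ester epimer drawn; the C4 epimer is equally usable)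
Conditions: SmI2 (2.5 equiv), hexamethylphosphoramide (HMPA), t-BuOH (2 equiv), THF, −78 °C, high dilution
Reagents that add atoms: none
Why: SmI2 reduces the C2 aldehyde to a samarium ketyl whose carbon adds to the unsubstituted terminus C3 of the 2-substituted acrylate, the ester-stabilised C4 radical is reduced by a second SmI2 to the trivalent samarium enolate, and t-BuOH protonates it. The closest known reaction type is the SmI2-mediated reductive aldehyde–enoate (ketyl–olefin) cyclisation that gives γ-hydroxy esters. Ring A closes in the 6-endo-trig mode, because the 5-exo attack on C4 would be polarity-mismatched, would build a quaternary carbon and would leave an unstabilised primary radical. C2 is set in a chair transition state built on the trans-diequatorial C1 and C4 arms of ring B, in which the bulky HMPA-solvated samarium alkoxide lies equatorial (2α) to avoid the 1,3-diaxial contact with the axial C20 methyl, while C4 is set only by protonation and is re-enolised in step 18. The step needs chemoselectivity for the aldehyde/acrylate pair over the two trisubstituted alkenes and the allylic ether, which the electron-poor acceptor and the low temperature should secure, and a non-chelated transition state, which HMPA should secure by saturating samarium. In one operation the monocyclic precursor becomes the complete trans-fused bicyclic core with the C2 carbinol in place and C4 armed for quaternisation.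

Step 18
Reactants: 28 methyl 2α-hydroxy-15-(4-methoxybenzyloxy)-18-norlabda-7,13E-dien-19-oate
Product: 29 methyl 2α-hydroxy-15-(4-methoxybenzyloxy)labda-7,13E-dien-19-oate
Conditions: LiN(i-Pr)2 (2.5 equiv), THF, −78 °C to −30 °C; then iodomethane, N,N'-dimethylpropyleneurea, −78 °C to −20 °C
Reagents that add atoms: iodomethane, IC
Why: The alkoxide–ester enolate dianion (as in Fráter–Seebach alkylations) should be C-methylated from the less hindered α (equatorial) face, anti to the axial C20 methyl, so that the new C18 methyl is α and the ester (C19) becomes axial β, the known preference for C4 ester enolates of 10-methyl trans-decalins.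

Step 19
Reactants: 29 methyl 2α-hydroxy-15-(4-methoxybenzyloxy)labda-7,13E-dien-19-oate
Product: 30 15-(4-methoxybenzyloxy)labda-7,13E-diene-2α,19-diol
Conditions: LiAlH4, THF, 0 °C to reflux
Reagents that add atoms: none
Why: LiAlH4 reduces the hindered neopentyl ester to the C19 primary alcohol without touching the alkenes or the PMB ether.

Step 20
Reactants: 30 15-(4-methoxybenzyloxy)labda-7,13E-diene-2α,19-diol
Product: 31 2α,19-bis(tert-butyldimethylsilyloxy)-15-(4-methoxybenzyloxy)labda-7,13E-diene
Conditions: TBS trifluoromethanesulfonate, 2,6-lutidine, CH2Cl2, 0 °C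
Reagents that add atoms: tert-butyldimethylsilyl trifluoromethanesulfonate, CC(C)(C)[Si](C)(C)OS(=O)(=O)C(F)(F)F
Why: The reactive silyl triflate silylates both the secondary C2 and the hindered neopentyl C19 hydroxyl, so that only O15 can be freed next.

Step 21
Reactants: 31 2α,19-bis(tert-butyldimethylsilyloxy)-15-(4-methoxybenzyloxy)labda-7,13E-diene
Product: 32 2α,19-bis(tert-butyldimethylsilyloxy)labda-7,13E-dien-15-ol
Conditions: 2,3-dichloro-5,6-dicyano-1,4-benzoquinone (DDQ), CH2Cl2, aqueous pH 7 buffer, 0 °C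
Reagents that add atoms: none
Why: Oxidative cleavage of the electron-rich benzyl ether (hydride abstraction, hydrolysis of the oxocarbenium ion) frees the allylic alcohol and leaves silyl ethers and alkenes intact.

Step 22
Reactants: 32 2α,19-bis(tert-butyldimethylsilyloxy)labda-7,13E-dien-15-ol
Product: 33 2α,19-bis(tert-butyldimethylsilyloxy)labda-7,13E-dien-15-yl acetate
Conditions: acetic anhydride, pyridine, 4-(dimethylamino)pyridine (cat.), CH2Cl2, rt
Reagents that add atoms: acetic anhydride, CC(=O)OC(C)=O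
Why: Acylation of the only free hydroxyl installs the C15 acetate without any regioselectivity question.

Step 23
Reactants: 33 2α,19-bis(tert-butyldimethylsilyloxy)labda-7,13E-dien-15-yl acetate
Product: 34 (2R,4S,5R,9S,10R)-2α,19-dihydroxylabda-7,13E-dien-15-yl acetate (CNP0165423.1)
Conditions: HF·pyridine, pyridine, THF, 0 °C to rt
Reagents that add atoms: none
Why: Buffered fluoride removes both silyl ethers while the primary allylic acetate survives.

**Compound list**

1 | (E)-4-methoxybut-3-en-2-one | CO/C=C/C(C)=O | starting material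
2 | (2R,5R)-2,5-diphenylpyrrolidine | N1[C@@H](c2ccccc2)CC[C@@H]1c1ccccc1 | starting material
3 | (E)-4-[(2R,5R)-2,5-diphenylpyrrolidin-1-yl]but-3-en-2-one | CC(=O)/C=C/N1[C@@H](c2ccccc2)CC[C@@H]1c1ccccc1 | intermediate
4 | (2R,5R)-1-[(1E)-3-(tert-butyldimethylsilyloxy)buta-1,3-dien-1-yl]-2,5-diphenylpyrrolidine | C=C(O[Si](C)(C)C(C)(C)C)/C=C/N1[C@@H](c2ccccc2)CC[C@@H]1c1ccccc1 | intermediate
5 | 3-(trimethylsilyl)prop-2-ynal | C[Si](C)(C)C#CC=O | starting material
6 | 2-(triphenylphosphoranylidene)propanal | CC(C=O)=P(c1ccccc1)(c1ccccc1)c1ccccc1 | starting material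
7 | (E)-2-methyl-5-(trimethylsilyl)pent-2-en-4-ynal | C[Si](C)(C)C#C/C=C(\C)C=O | intermediate
8 | Diels–Alder adduct: 4-(tert-butyldimethylsilyloxy)-2-[(2R,5R)-2,5-diphenylpyrrolidin-1-yl]-1-methyl-6-[(trimethylsilyl)ethynyl]cyclohex-3-ene-1-carbaldehyde (formyl trans to alkynyl, cis to amino; 5β-alkynyl, 10α-CHO, 9α-N) | O=C[C@]1(C)[C@H](N2[C@@H](c3ccccc3)CC[C@@H]2c2ccccc2)C=C(O[Si](C)(C)C(C)(C)C)C[C@H]1C#C[Si](C)(C)C | intermediate
9 | (1R,6R)-1-methyl-4-oxo-6-[(trimethylsilyl)ethynyl]cyclohex-2-ene-1-carbaldehyde | O=C[C@]1(C)C=CC(=O)C[C@H]1C#C[Si](C)(C)C | intermediate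
10 | (1S,6R)-3-iodo-1-methyl-4-oxo-6-[(trimethylsilyl)ethynyl]cyclohex-2-ene-1-carbaldehyde | O=C[C@]1(C)C=C(I)C(=O)C[C@H]1C#C[Si](C)(C)C | intermediate
11 | (1R,6R)-1,3-dimethyl-4-oxo-6-[(trimethylsilyl)ethynyl]cyclohex-2-ene-1-carbaldehyde | O=C[C@]1(C)C=C(C)C(=O)C[C@H]1C#C[Si](C)(C)C | intermediate
12 | (methoxymethyl)triphenylphosphonium chloride | COC[P+](c1ccccc1)(c1ccccc1)c1ccccc1.[Cl-] | starting material
13 | (4R,5R)-4-(2-methoxyethenyl)-2,4-dimethyl-5-[(trimethylsilyl)ethynyl]cyclohex-2-en-1-one (E/Z mixture at the enol ether) | COC=C[C@]1(C)C=C(C)C(=O)C[C@H]1C#C[Si](C)(C)C | intermediate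
14 | (1S,4R,5R)-4-(2-methoxyethenyl)-2,4-dimethyl-5-[(trimethylsilyl)ethynyl]cyclohex-2-en-1-ol (7β-OH, cis to the 5β-alkynyl group) | COC=C[C@]1(C)C=C(C)[C@@H](O)C[C@H]1C#C[Si](C)(C)C | intermediate
15 | (1S,4R,5R)-4-(2-methoxyethenyl)-2,4-dimethyl-5-[(trimethylsilyl)ethynyl]cyclohex-2-en-1-yl 2-(diphenylphosphino)benzoate | COC=C[C@]1(C)C=C(C)[C@@H](OC(=O)c2ccccc2P(c2ccccc2)c2ccccc2)C[C@H]1C#C[Si](C)(C)C | intermediate
16 | 4-(tert-butyldimethylsilyloxy)but-1-yne | C#CCCO[Si](C)(C)C(C)(C)C | starting material
17 | [(1E)-4-(tert-butyldimethylsilyloxy)-2-methylbut-1-en-1-yl]dimethylalane | C/C(CCO[Si](C)(C)C(C)(C)C)=C\[Al](C)C | intermediate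
18 | (2E)-5-(tert-butyldimethylsilyloxy)-3-methylpent-2-en-1-ol | OC/C=C(\C)CCO[Si](C)(C)C(C)(C)C | intermediate
19 | tert-butyl{[(3E)-5-(4-methoxybenzyloxy)-3-methylpent-3-en-1-yl]oxy}dimethylsilane | COc1ccc(COC/C=C(\C)CCO[Si](C)(C)C(C)(C)C)cc1 | intermediate
20 | (3E)-5-(4-methoxybenzyloxy)-3-methylpent-3-en-1-ol | COc1ccc(COC/C=C(\C)CCO)cc1 | intermediate
21 | 1-{[(2E)-5-bromo-3-methylpent-2-en-1-yl]oxymethyl}-4-methoxybenzene | COc1ccc(COC/C=C(\C)CCBr)cc1 | intermediate
22 | [(3E)-5-(4-methoxybenzyloxy)-3-methylpent-3-en-1-yl]magnesium bromide | COc1ccc(COC/C=C(\C)CC[Mg]Br)cc1 | intermediate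
23 | ring-B silylalkyne: cyclohex-7-ene with 9β-[(3E)-5-(4-methoxybenzyloxy)-3-methylpent-3-enyl], 8,10β-dimethyl, 10α-(2-methoxyethenyl), 5β-[(trimethylsilyl)ethynyl] (9α-H, 5α-H) | COc1ccc(COC/C=C(\C)CC[C@H]2C(C)=CC[C@@H](C#C[Si](C)(C)C)[C@]2(C)C=COC)cc1 | intermediate
24 | ring-B alkyne: as 23 with 5β-ethynyl | COc1ccc(COC/C=C(\C)CC[C@H]2C(C)=CC[C@@H](C#C)[C@]2(C)C=COC)cc1 | intermediate
25 | alkenylalane: as 24 with 5β-[1-(diisobutylalumanyl)ethenyl] | COc1ccc(COC/C=C(\C)CC[C@H]2C(C)=CC[C@@H](C(=C)[Al](CC(C)C)CC(C)C)[C@]2(C)C=COC)cc1 | intermediate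
26 | ring-B acrylate: as 24 with 5β-[1-(methoxycarbonyl)ethenyl] | COc1ccc(COC/C=C(\C)CC[C@H]2C(C)=CC[C@@H](C(=C)C(=O)OC)[C@]2(C)C=COC)cc1 | intermediate
27 | ring-B aldehyde acrylate: as 26 with 10α-(2-oxoethyl) | COc1ccc(COC/C=C(\C)CC[C@H]2C(C)=CC[C@@H](C(=C)C(=O)OC)[C@]2(C)CC=O)cc1 | intermediate
28 | methyl 2α-hydroxy-15-(4-methoxybenzyloxy)-18-norlabda-7,13E-dien-19-oate (4β-ester epimer drawn) | COc1ccc(COC/C=C(\C)CC[C@H]2C(C)=CC[C@H]3[C@@H](C(=O)OC)C[C@H](O)C[C@]23C)cc1 | intermediate
29 | methyl 2α-hydroxy-15-(4-methoxybenzyloxy)labda-7,13E-dien-19-oate | COc1ccc(COC/C=C(\C)CC[C@H]2C(C)=CC[C@H]3[C@@](C)(C(=O)OC)C[C@H](O)C[C@]23C)cc1 | intermediate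
30 | 15-(4-methoxybenzyloxy)labda-7,13E-diene-2α,19-diol | COc1ccc(COC/C=C(\C)CC[C@H]2C(C)=CC[C@H]3[C@@](C)(CO)C[C@H](O)C[C@]23C)cc1 | intermediate
31 | 2α,19-bis(tert-butyldimethylsilyloxy)-15-(4-methoxybenzyloxy)labda-7,13E-diene | COc1ccc(COC/C=C(\C)CC[C@H]2C(C)=CC[C@H]3[C@@](C)(CO[Si](C)(C)C(C)(C)C)C[C@H](O[Si](C)(C)C(C)(C)C)C[C@]23C)cc1 | intermediate
32 | 2α,19-bis(tert-butyldimethylsilyloxy)labda-7,13E-dien-15-ol | OC/C=C(\C)CC[C@H]1C(C)=CC[C@H]2[C@@](C)(CO[Si](C)(C)C(C)(C)C)C[C@H](O[Si](C)(C)C(C)(C)C)C[C@]12C | intermediate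
33 | 2α,19-bis(tert-butyldimethylsilyloxy)labda-7,13E-dien-15-yl acetate | CC(=O)OC/C=C(\C)CC[C@H]1C(C)=CC[C@H]2[C@@](C)(CO[Si](C)(C)C(C)(C)C)C[C@H](O[Si](C)(C)C(C)(C)C)C[C@]12C | intermediate
34 | (2R,4S,5R,9S,10R)-2α,19-dihydroxylabda-7,13E-dien-15-yl acetate (CNP0165423.1) | CC(=O)OC/C=C(\C)CC[C@H]1C(C)=CC[C@H]2[C@@](C)(CO)C[C@H](O)C[C@]12C | target

**Step count and risks**

Total step count: 23. Longest linear sequence: 18 steps (steps 1, 2, 4–9, 14–23).

Steps most likely to fail:

1. Step 14. Copper delivery to C9, which lies next to the quaternary C10, may be slow, so that direct substitution at C7 or attack of the magnesium reagent on the ester carbonyl takes over. The fallback replaces the intermolecular substitution by a sigmatropic transfer. It sets out from 14 and comes back to the route at 24. Alcohol 14 is heated with N,N-dimethylacetamide dimethyl acetal (xylene, 140 °C), and the Eschenmoser–Claisen rearrangement, suprafacial from the 7β oxygen to the β face of C9, should give the γ,δ-unsaturated dimethylamide F1. LiBHEt3 reduces the amide to the primary alcohol F2, and I2/PPh3/imidazole gives the iodide F3. Iodine–lithium exchange (t-BuLi, −78 °C), transmetalation with CuBr·SMe2 and syn-carbocupration of ethyl but-2-ynoate at −78 °C should give the (E)-enoate F4. i-Bu2AlH reduces it to the allylic alcohol F5, NaH/4-methoxybenzyl chloride gives 23, and K2CO3/MeOH converts 23 into 24.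

2. Step 15. Aluminium hydride chemistry may go off course (deprotonation of the alkyne, hydrometalation with the opposite regiochemistry, nickel hydride attack on the allylic ether), or acylation of the hindered alkenylalane may stall. The fallback uses a different C–C bond-forming event. It sets out from 24 and comes back at 27. Palladium-catalysed Markovnikov methoxycarbonylation (Pd(OAc)2, 2-(diphenylphosphino)pyridine, methanesulfonic acid (cat.), CO, MeOH, 50 °C; hydridopalladium insertion, CO insertion, methanolysis) should build the acrylate. The acidic methanol at the same time converts the enol ether into the dimethyl acetal, so the product is the acrylate dimethyl acetal F6, which 0.5 M aqueous HCl in THF hydrolyses to 27.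

3. Step 17. Chelation of trivalent samarium between the ketyl oxygen and the ester carbonyl may steer the oxygen axial (2β), or simple carbonyl reduction and pinacol dimerisation may outrun the 6-endo closure. The fallback forms the same bond by polar umpolung instead of a radical. It sets out from 27 and comes back at 28. An intramolecular Stetter reaction (3-benzyl-5-(2-hydroxyethyl)-4-methylthiazolium chloride, Et3N, dioxane, 80 °C), in which the Breslow intermediate of the C2 aldehyde adds to C3 of the acrylate, should give the 2-oxo ester F7. Reduction of the ketone with SmI2/H2O in THF, which is expected to favour the more stable equatorial alcohol, gives 28; any 2β epimer is returned to F7 by Dess–Martin oxidation.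

Further compounds
F1 | step 14 | N,N-dimethylamide: cyclohex-7-ene with 9β-[2-(dimethylamino)-2-oxoethyl], 8,10β-dimethyl, 10α-(2-methoxyethenyl), 5β-[(trimethylsilyl)ethynyl] | CN(C)C(=O)C[C@H]1C(C)=CC[C@@H](C#C[Si](C)(C)C)[C@]1(C)C=COC
F2 | step 14 | primary alcohol: as F1 with 9β-(2-hydroxyethyl) | OCC[C@H]1C(C)=CC[C@@H](C#C[Si](C)(C)C)[C@]1(C)C=COC
F3 | step 14 | iodide: as F1 with 9β-(2-iodoethyl) | ICC[C@H]1C(C)=CC[C@@H](C#C[Si](C)(C)C)[C@]1(C)C=COC
F4 | step 14 | ethyl (2E)-enoate: as F1 with 9β-[(3E)-5-ethoxy-3-methyl-5-oxopent-3-enyl] | CCOC(=O)/C=C(\C)CC[C@H]1C(C)=CC[C@@H](C#C[Si](C)(C)C)[C@]1(C)C=COC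
F5 | step 14 | allylic alcohol: as F1 with 9β-[(3E)-5-hydroxy-3-methylpent-3-enyl] | OC/C=C(\C)CC[C@H]1C(C)=CC[C@@H](C#C[Si](C)(C)C)[C@]1(C)C=COC
F6 | step 15 | acrylate dimethyl acetal: as 26 with 10α-(2,2-dimethoxyethyl) | COc1ccc(COC/C=C(\C)CC[C@H]2C(C)=CC[C@@H](C(=C)C(=O)OC)[C@]2(C)CC(OC)OC)cc1
F7 | step 17 | methyl 15-(4-methoxybenzyloxy)-2-oxo-18-norlabda-7,13E-dien-19-oate (C4 epimers) | COc1ccc(COC/C=C(\C)CC[C@H]2C(C)=CC[C@H]3[C@@H](C(=O)OC)CC(=O)C[C@]23C)cc1
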